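**Plan**

- The retrosynthesis cuts both bonds of the ketone carbon: the one to C1 of ring A and the one to C1' of ring B. The carbonyl carbon itself becomes carbon monoxide.
- This works because C1', C2' and C3' of ring B (acyl, prenyl, hydroxyl) map onto C3, C2 and C1 of 2-prenylcyclohexane-1,3-dione. Ring B can therefore enter as a cyclohexenone bearing tin at C3, and ring A as an aryl iodide.
- Forward, ring B branch: cyclohexane-1,3-dione is C-prenylated, converted to the enol triflate and stannylated. Ring A branch: 4,6-dibromoresorcinol is MOM-protected, prenylated and iodinated.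
- Aryl iodide, CO and alkenylstannane are joined in one palladium-catalysed step. Dehydrogenation of the cyclohexenone to the C3' phenol and MOM removal finish the route. No ring is formed at any stage.
- The target has no stereocentre and no stereogenic alkene, so no stereocontrol is needed.

Key step: step 7

Remark: the tin substituents of the ring B partner are taken as methyl, because a tetrasubstituted alkenylstannane transmetalates faster as Me3Sn than as Bu3Sn and (Me3Sn)2 is the more reliable partner for enol triflates.

**Route**

Step 1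
Reactants: 1 cyclohexane-1,3-dione; 2 prenyl bromide (1-bromo-3-methylbut-2-ene)
Product: 3 2-(3-methylbut-2-enyl)cyclohexane-1,3-dione
Conditions: KOH (1.0 equiv), H2O, 0 °C → rt; then acidify
Reagents that add atoms: none
Why: C-alkylation of the 1,3-dione enolate by an allylic bromide in water, where solvation of the enolate oxygens disfavours O-alkylation, should take place at C2, the only doubly activated carbon of the symmetrical dione.

Step 2
Reactants: 3 2-(3-methylbut-2-enyl)cyclohexane-1,3-dione
Product: 4 2-(3-methylbut-2-enyl)-3-oxocyclohex-1-en-1-yl trifluoromethanesulfonate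
Conditions: Tf2O, pyridine, CH2Cl2, −78 → 0 °C
Reagents that add atoms: triflic anhydride, O=S(=O)(OS(=O)(=O)C(F)(F)F)C(F)(F)F
Why: O-sulfonylation of the enol form of the vinylogous acid (enol triflate formation) can give only one product because the two carbonyl groups of 3 are equivalent.

Step 3
Reactants: 4 2-(3-methylbut-2-enyl)-3-oxocyclohex-1-en-1-yl trifluoromethanesulfonate
Product: 5 2-(3-methylbut-2-enyl)-3-(trimethylstannyl)cyclohex-2-en-1-one
Conditions: (Me3Sn)2, Pd(PPh3)4 (5 mol %), LiCl, THF, 65 °C
Reagents that add atoms: hexamethyldistannane, C[Sn](C)(C)[Sn](C)(C)C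
Why: Palladium-catalysed stannylation of an enol triflate with a distannane (oxidative addition, chloride-assisted tin-to-palladium transmetalation, reductive elimination) is an established entry to beta-stannyl enones from beta-triflyloxy enones.

Step 4
Reactants: 6 4,6-dibromoresorcinol
Product: 7 1,5-dibromo-2,4-bis(methoxymethoxy)benzene
Conditions: MOMCl, iPr2NEt, CH2Cl2, 0 °C → rt
Reagents that add atoms: chloromethyl methyl ether, COCCl
Why: Base-mediated O-alkylation of both phenols with the alpha-chloro ether (MOM protection) removes the acidic protons and installs ortho-coordinating groups for the bromine-lithium exchanges that follow.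

Step 5
Reactants: 7 1,5-dibromo-2,4-bis(methoxymethoxy)benzene; 2 prenyl bromide
Product: 10 1-bromo-2,4-bis(methoxymethoxy)-5-(3-methylbut-2-enyl)benzene, via aryllithium 8 (not isolated), via arylcopper 9 (not isolated)
Conditions: n-BuLi (1.0 equiv), THF, −78 °C; CuBr·SMe2 (1.0 equiv), −78 → −40 °C; prenyl bromide, −40 → 0 °C
Reagents that add atoms: none
Why: Bromine-lithium exchange with one equivalent of n-BuLi should stop at the monolithium stage because a second exchange would place two carbanions on one ring, and the derived arylcopper undergoes copper-mediated allylic substitution at the unhindered primary carbon of prenyl bromide (SN2 and not SN2').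

Step 6
Reactants: 10 1-bromo-2,4-bis(methoxymethoxy)-5-(3-methylbut-2-enyl)benzene
Product: 12 1-iodo-2,4-bis(methoxymethoxy)-5-(3-methylbut-2-enyl)benzene, via aryllithium 11 (not isolated)
Conditions: n-BuLi, THF, −78 °C; I2, −78 °C → rt; aq. Na2S2O3
Reagents that add atoms: iodine, II
Why: A second bromine-lithium exchange followed by iodinolysis of the aryllithium turns the remaining bromide into the iodide needed for fast oxidative addition, the exchange being much faster at −78 °C than deprotonation between the two MOM ethers.

Step 7
Reactants: 12 1-iodo-2,4-bis(methoxymethoxy)-5-(3-methylbut-2-enyl)benzene; 13 carbon monoxide; 5 2-(3-methylbut-2-enyl)-3-(trimethylstannyl)cyclohex-2-en-1-one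
Product: 14 3-[2,4-bis(methoxymethoxy)-5-(3-methylbut-2-enyl)benzoyl]-2-(3-methylbut-2-enyl)cyclohex-2-en-1-one
Conditions: Pd2(dba)3 (2.5 mol %), AsPh3 (20 mol %), CuI (10 mol %), CO (3 bar), NMP, 60 °C
Reagents that add atoms: none
Why: Aryl iodide 12 adds oxidatively to zerovalent palladium, CO inserts into the aryl-palladium bond to give the aroylpalladium iodide, the alkenyl group of 5 is handed over through a transient alkenylcopper formed with CuI, and reductive elimination releases enedione 14 and regenerates zerovalent palladium. The closest known reaction type is the carbonylative Stille coupling of aryl iodides with alkenylstannanes to aryl vinyl ketones, here in the copper-assisted form used for hindered or electron-poor stannanes. No ring is closed and no stereocentre is created; the two new skeletal bonds are C1 of ring A to the carbonyl carbon and the carbonyl carbon to C3 of the cyclohexenone, the future C1' of ring B. The selectivity needed is CO insertion ahead of transmetalation, so that the CO-free aryl-alkenyl coupling product does not form: the electron-rich aryl group migrates readily to CO, 3 bar of CO keeps the aroyl complex populated, and the tetrasubstituted electron-poor stannane transmetalates only slowly. AsPh3, CuI and the trimethylstannyl group are chosen to make that slow transmetalation still fast enough to outrun protodestannylation. The aroylpalladium sits on ring A, remote from both prenyl alkenes, so an acyl-Heck cyclisation cannot intervene.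

Step 8
Reactants: 14 3-[2,4-bis(methoxymethoxy)-5-(3-methylbut-2-enyl)benzoyl]-2-(3-methylbut-2-enyl)cyclohex-2-en-1-one
Product: 16 [2,4-bis(methoxymethoxy)-5-(3-methylbut-2-enyl)phenyl][2-(3-methylbut-2-enyl)-3-(trimethylsilyloxy)cyclohexa-1,3-dien-1-yl]methanone, via lithium dienolate 15 (not isolated)
Conditions: LiN(SiMe3)2 (1.1 equiv), THF, −78 °C; TMSCl, −78 → 0 °C; non-aqueous work-up, used crude
Reagents that add atoms: chlorotrimethylsilane, C[Si](C)(C)Cl
Why: Kinetic deprotonation of the enone at the alpha' carbon C6 by the hindered amide followed by O-silylation (kinetic silyl dienol ether formation) should give the cross-conjugated 2-silyloxydiene, and the aryl ketone has no alpha hydrogen of its own to compete.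

Step 9
Reactants: 16 [2,4-bis(methoxymethoxy)-5-(3-methylbut-2-enyl)phenyl][2-(3-methylbut-2-enyl)-3-(trimethylsilyloxy)cyclohexa-1,3-dien-1-yl]methanone
Product: 18 [2,4-bis(methoxymethoxy)-5-(3-methylbut-2-enyl)phenyl][3-hydroxy-2-(3-methylbut-2-enyl)phenyl]methanone, via cyclohexa-2,5-dienone 17 (not isolated)
Conditions: Pd(OAc)2 (1.0 equiv, divalent palladium, no excess), MeCN, rt
Reagents that add atoms: none
Why: In this Saegusa-Ito oxidation the silyl enol ether should pass to a palladium enolate at C6, beta-hydride elimination from C5 gives cyclohexa-2,5-dienone 17, and this keto tautomer of a phenol enolises at once to aromatic ring B.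

Step 10
Reactants: 18 [2,4-bis(methoxymethoxy)-5-(3-methylbut-2-enyl)phenyl][3-hydroxy-2-(3-methylbut-2-enyl)phenyl]methanone
Product: 19 cudraphenone B
Conditions: HCl (3 M aq., few equiv), MeOH, rt → 40 °C
Reagents that add atoms: none
Why: Acid-catalysed acetal exchange with methanol (MOM ether cleavage) should free both phenols of ring A under conditions mild enough for ortho-prenyl phenols, as is usual at the end of prenylated polyphenol syntheses.

**Compound list**

1 | cyclohexane-1,3-dione | O=C1CCCC(=O)C1 | starting material
2 | prenyl bromide (1-bromo-3-methylbut-2-ene) | CC(C)=CCBr | starting material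
3 | 2-(3-methylbut-2-enyl)cyclohexane-1,3-dione | CC(C)=CCC1C(=O)CCCC1=O | intermediate
4 | 2-(3-methylbut-2-enyl)-3-oxocyclohex-1-en-1-yl trifluoromethanesulfonate | CC(C)=CCC1=C(OS(=O)(=O)C(F)(F)F)CCCC1=O | intermediate
5 | 2-(3-methylbut-2-enyl)-3-(trimethylstannyl)cyclohex-2-en-1-one | C[Sn](C)(C)C1=C(CC=C(C)C)C(=O)CCC1 | intermediate
6 | 4,6-dibromoresorcinol | Oc1cc(O)c(Br)cc1Br | starting material
7 | 1,5-dibromo-2,4-bis(methoxymethoxy)benzene | COCOc1cc(OCOC)c(Br)cc1Br | intermediate
8 | [5-bromo-2,4-bis(methoxymethoxy)phenyl]lithium | [Li]c1cc(Br)c(OCOC)cc1OCOC | intermediate (not isolated)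
9 | [5-bromo-2,4-bis(methoxymethoxy)phenyl]copper | [Cu]c1cc(Br)c(OCOC)cc1OCOC | intermediate (not isolated)
10 | 1-bromo-2,4-bis(methoxymethoxy)-5-(3-methylbut-2-enyl)benzene | CC(C)=CCc1cc(Br)c(OCOC)cc1OCOC | intermediate
11 | [2,4-bis(methoxymethoxy)-5-(3-methylbut-2-enyl)phenyl]lithium | [Li]c1cc(CC=C(C)C)c(OCOC)cc1OCOC | intermediate (not isolated)
12 | 1-iodo-2,4-bis(methoxymethoxy)-5-(3-methylbut-2-enyl)benzene | CC(C)=CCc1cc(I)c(OCOC)cc1OCOC | intermediate
13 | carbon monoxide | [C-]#[O+] | starting material
14 | 3-[2,4-bis(methoxymethoxy)-5-(3-methylbut-2-enyl)benzoyl]-2-(3-methylbut-2-enyl)cyclohex-2-en-1-one | CC(C)=CCc1cc(C(=O)C2=C(CC=C(C)C)C(=O)CCC2)c(OCOC)cc1OCOC | intermediate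
15 | lithium 5-[2,4-bis(methoxymethoxy)-5-(3-methylbut-2-enyl)benzoyl]-6-(3-methylbut-2-enyl)cyclohexa-1,5-dien-1-olate | [Li]OC1=CCCC(C(=O)c2cc(CC=C(C)C)c(OCOC)cc2OCOC)=C1CC=C(C)C | intermediate (not isolated)
16 | [2,4-bis(methoxymethoxy)-5-(3-methylbut-2-enyl)phenyl][2-(3-methylbut-2-enyl)-3-(trimethylsilyloxy)cyclohexa-1,3-dien-1-yl]methanone | C[Si](C)(C)OC1=CCCC(C(=O)c2cc(CC=C(C)C)c(OCOC)cc2OCOC)=C1CC=C(C)C | intermediate
17 | 3-[2,4-bis(methoxymethoxy)-5-(3-methylbut-2-enyl)benzoyl]-2-(3-methylbut-2-enyl)cyclohexa-2,5-dien-1-one | CC(C)=CCc1cc(C(=O)C2=C(CC=C(C)C)C(=O)C=CC2)c(OCOC)cc1OCOC | intermediate (not isolated)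
18 | [2,4-bis(methoxymethoxy)-5-(3-methylbut-2-enyl)phenyl][3-hydroxy-2-(3-methylbut-2-enyl)phenyl]methanone | CC(C)=CCc1cc(C(=O)c2cccc(O)c2CC=C(C)C)c(OCOC)cc1OCOC | intermediate
19 | cudraphenone B, [2,4-dihydroxy-5-(3-methylbut-2-enyl)phenyl][3-hydroxy-2-(3-methylbut-2-enyl)phenyl]methanone | CC(C)=CCc1cc(C(=O)c2cccc(O)c2CC=C(C)C)c(O)cc1O | target

**Step count and risks**

Total step count: 10 steps.
Longest linear sequence: 7 steps (steps 4, 5, 6, 7, 8, 9, 10 from 6; the ring B branch through steps 1, 2, 3 is equally long).

Steps most likely to fail: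

1. Step 7. Transmetalation from the tetrasubstituted, electron-poor alkenylstannane to the hindered ortho-alkoxy aroylpalladium may be too slow. Protodestannylation, reduction of the aroyl complex or CO-free direct coupling would then take over. The fallback reverses the polarity of the bond to the ring B carbon and sets out from bromide 10 and triflate 4. Aryllithium 11, generated from 10 as in step 6, is quenched with DMF to give 2,4-bis(methoxymethoxy)-5-(3-methylbut-2-enyl)benzaldehyde F1. A Nozaki-Hiyama-Kishi coupling of F1 with enol triflate 4 (CrCl2, NiCl2 cat., DMF, rt) follows, in which the alkenylchromium adds to the aldehyde and leaves the ring ketone alone. It should give racemic 3-{[2,4-bis(methoxymethoxy)-5-(3-methylbut-2-enyl)phenyl](hydroxy)methyl}-2-(3-methylbut-2-enyl)cyclohex-2-en-1-one F2. Oxidation of this allylic and benzylic alcohol with MnO2 in CH2Cl2 comes back to the route at enedione 14.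

2. Step 9. Divalent palladium may engage the prenyl alkenes or cyclise the newly formed ortho-prenyl phenol oxidatively (Wacker-type ring closure). The labile silyl dienol ether may also simply hydrolyse back to the enone. The fallback replaces the palladium-mediated dehydrogenation by a selenoxide elimination and sets out from enedione 14. Lithium dienolate 15, formed as in step 8, is trapped at −78 °C with PhSeCl to give racemic 3-[2,4-bis(methoxymethoxy)-5-(3-methylbut-2-enyl)benzoyl]-2-(3-methylbut-2-enyl)-6-(phenylselanyl)cyclohex-2-en-1-one F3. Oxidation with NaIO4 (NaHCO3, THF/H2O, 0 °C → rt) and syn-elimination of the selenoxide lead through dienone 17 back to the route at phenol 18.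

3. Step 10. Under Brønsted acid the ortho-prenyl phenols may cyclise to 2,2-dimethylchromans, or HCl or methanol may add across the prenyl alkenes, before both MOM ethers are gone. The fallback avoids protic acid by exchanging the acetals for silyl ethers and sets out from 18. TMSOTf and 2,2'-bipyridyl in MeCN at 0 °C convert aryl MOM ethers, through N-(methoxymethyl)bipyridinium salts, into aryl trimethylsilyl ethers and silylate the free phenol as well. This gives [2,4-bis(trimethylsilyloxy)-5-(3-methylbut-2-enyl)phenyl][2-(3-methylbut-2-enyl)-3-(trimethylsilyloxy)phenyl]methanone F4. Addition of water at rt hydrolyses the three silyl ethers at near-neutral pH and comes back to the route at target 19.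

**Further compounds**

F1 | step 7 | 2,4-bis(methoxymethoxy)-5-(3-methylbut-2-enyl)benzaldehyde | CC(C)=CCc1cc(C=O)c(OCOC)cc1OCOC
F2 | step 7 | racemic 3-{[2,4-bis(methoxymethoxy)-5-(3-methylbut-2-enyl)phenyl](hydroxy)methyl}-2-(3-methylbut-2-enyl)cyclohex-2-en-1-one | CC(C)=CCc1cc(C(O)C2=C(CC=C(C)C)C(=O)CCC2)c(OCOC)cc1OCOC
F3 | step 9 | racemic 3-[2,4-bis(methoxymethoxy)-5-(3-methylbut-2-enyl)benzoyl]-2-(3-methylbut-2-enyl)-6-(phenylselanyl)cyclohex-2-en-1-one | CC(C)=CCc1cc(C(=O)C2=C(CC=C(C)C)C(=O)C([Se]c3ccccc3)CC2)c(OCOC)cc1OCOC
F4 | step 10 | [2,4-bis(trimethylsilyloxy)-5-(3-methylbut-2-enyl)phenyl][2-(3-methylbut-2-enyl)-3-(trimethylsilyloxy)phenyl]methanone | CC(C)=CCc1cc(C(=O)c2cccc(O[Si](C)(C)C)c2CC=C(C)C)c(O[Si](C)(C)C)cc1O[Si](C)(C)C
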